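The plan cuts ring C at O1–C8a and C4–C4a. Both bonds end on neighbouring ring A carbons, and C4a has the C5 oxygen next to it, so ring A can enter as a 3-alkoxyaryne. In one operation, fluoride unmasks this aryne from an ortho-silylaryl triflate that holds the prenyl group between two MOM ethers. The oxygen terminus of a methyl 2-aryl-3-hydroxyacrylate enolate then bonds to the aryne carbon meta to the alkoxy substituent. The carbanion left beside that substituent attacks the ester carbonyl. This builds the pyranone and gives the protected 6-prenylisoflavone. C8 is then iodinated, magnesiated and joined to an (R)-epoxide. Dehydration and deprotection complete the synthesis.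

Key step: step 10

Assumption: the side-chain carbinol carbon C2'' is read as R from the SMILES. Methyl (R)-glycidate is taken as commercial. Enol 18 is a mobile E/Z and keto–enol mixture, so its SMILES carries no double-bond descriptor.

Step 1
Reactants: 1 phloroglucinol
Product: 2 3,5-bis(methoxymethoxy)phenol
Conditions: NaH (2.0 equiv), MOMCl (2.0 equiv), DMF, 0 °C → rt
Reagents that add atoms: chloromethyl methyl ether, COCCl
Why: Williamson-type O-alkylation with a hard chloromethyl ether stops statistically at the bis-ether when two equivalents are used, and the mono- and tris-ethers are separable by chromatography and can be recycled.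

Step 2
Reactants: 2 3,5-bis(methoxymethoxy)phenol
Product: 3 [3,5-bis(methoxymethoxy)phenoxy]triisopropylsilane
Conditions: TIPSCl, imidazole, DMF, rt
Reagents that add atoms: triisopropylsilyl chloride, CC(C)[Si](Cl)(C(C)C)C(C)C
Why: Imidazole-promoted silylation masks the acidic phenol with a bulky, poorly coordinating group that keeps the next lithiation away from its own ortho positions.

Step 3
Reactants: 3 [3,5-bis(methoxymethoxy)phenoxy]triisopropylsilane; 4 prenyl bromide (1-bromo-3-methylbut-2-ene)
Product: 6 [3,5-bis(methoxymethoxy)-4-(3-methylbut-2-enyl)phenoxy]triisopropylsilane, via aryllithium 5 (not isolated)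
Conditions: n-BuLi, THF, 0 °C; then 4, −78 °C → rt
Reagents that add atoms: none
Why: Directed ortho-metalation occurs at the carbon flanked by both chelating MOM ethers, and the aryllithium displaces the primary allylic bromide in an SN2 alkylation.

Step 4
Reactants: 6 [3,5-bis(methoxymethoxy)-4-(3-methylbut-2-enyl)phenoxy]triisopropylsilane
Product: 7 3,5-bis(methoxymethoxy)-4-(3-methylbut-2-enyl)phenol
Conditions: TBAF, AcOH, THF, 0 °C
Reagents that add atoms: none
Why: Buffered fluoride desilylation of an aryl silyl ether leaves the MOM ethers and the alkene untouched and gives a mirror-symmetric phenol with two equivalent ortho positions.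

Step 5
Reactants: 7 3,5-bis(methoxymethoxy)-4-(3-methylbut-2-enyl)phenol
Product: 8 2-bromo-3,5-bis(methoxymethoxy)-4-(3-methylbut-2-enyl)phenol
Conditions: NBS (1.0 equiv), CH2Cl2, −78 → −20 °C, dark
Reagents that add atoms: N-bromosuccinimide, O=C1CCC(=O)N1Br
Why: Electrophilic aromatic bromination of a free phloroglucinol-type phenol should outrun attack on the trisubstituted alkene at low temperature, since the para position is blocked, both ortho positions are identical, and one equivalent limits double bromination.

Step 6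
Reactants: 8 2-bromo-3,5-bis(methoxymethoxy)-4-(3-methylbut-2-enyl)phenol
Product: 12 3,5-bis(methoxymethoxy)-4-(3-methylbut-2-enyl)-2-(trimethylsilyl)phenyl trifluoromethanesulfonate, via bromoaryl silyl ether 9 (not isolated), via aryllithium 10 (not isolated), via lithium silylphenoxide 11 (not isolated)
Conditions: HMDS, THF, 65 °C, then evaporate; n-BuLi, THF, −78 °C; Tf2O, −78 → 0 °C
Reagents that add atoms: hexamethyldisilazane, C[Si](C)(C)N[Si](C)(C)C; trifluoromethanesulfonic anhydride, O=S(=O)(OS(=O)(=O)C(F)(F)F)C(F)(F)F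
Why: O-silylation, bromine–lithium exchange, retro-Brook rearrangement (anionic O→C silyl shift) and triflation of the freed phenoxide are the standard entry to ortho-silylaryl triflates, and they place silicon between OTf and OMOM.

Step 7
Reactants: 13 3,4-dihydroxyphenylacetic acid
Product: 14 methyl 3,4-dihydroxyphenylacetate
Conditions: MeOH, H2SO4 (cat.), reflux
Reagents that add atoms: methanol, CO
Why: Fischer esterification in excess methanol converts the acid without affecting the catechol.

Step 8
Reactants: 14 methyl 3,4-dihydroxyphenylacetate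
Product: 15 methyl 3,4-bis(methoxymethoxy)phenylacetate
Conditions: MOMCl, i-Pr2NEt, CH2Cl2, 0 °C → rt
Reagents that add atoms: chloromethyl methyl ether, COCCl
Why: Amine-mediated O-alkylation of both phenols gives the MOM ethers, and the base is too weak to enolise the ester.

Step 9
Reactants: 15 methyl 3,4-bis(methoxymethoxy)phenylacetate; 16 methyl formate
Product: 18 methyl 2-[3,4-bis(methoxymethoxy)phenyl]-3-hydroxyprop-2-enoate, via sodium enolate 17 (not isolated)
Conditions: NaH, 16 (excess), THF, 0 °C → rt; then AcOH, 0 °C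
Reagents that add atoms: none
Why: The crossed Claisen condensation with non-enolisable methyl formate is driven by formation of the stabilised enolate, and mild acidification frees the enol without harming the MOM ethers.

Step 10
Reactants: 12 3,5-bis(methoxymethoxy)-4-(3-methylbut-2-enyl)-2-(trimethylsilyl)phenyl trifluoromethanesulfonate; 18 methyl 2-[3,4-bis(methoxymethoxy)phenyl]-3-hydroxyprop-2-enoate
Product: 22 5,7,3',4'-tetrakis(methoxymethoxy)-6-(3-methylbut-2-enyl)isoflavone, via caesium enolate 19 (not isolated), via aryne 20 (not isolated), via aryl anion 21 (not isolated)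
Conditions: CsF (4 equiv), 18 (1.3 equiv), 4 Å MS, THF (0.05 M), 65 °C, sealed tube
Reagents that add atoms: none
Why: Proposed new method: CsF strips the silyl group of 12 with loss of triflate to give aryne 20, the oxygen of caesium enolate 19 bonds to the aryne carbon meta to the flanking OMOM group (future C8a), and aryl anion 21, located ortho to that OMOM group (future C4a), attacks the cis-disposed ester with loss of methoxide. The closest known reaction types are the fluoride-induced annulation of arynes with salicylate esters to xanthones, of which this is the enol (vinylogous acid) version, and the aryne acyl-alkylation of beta-keto esters, which marks the competing attack through carbon. Ring C closes by a 6-exo-trig addition–elimination at the ester carbonyl, and no stereocentre is formed. The aryne regioselectivity that the step needs is secured by the inductive pull and bond-angle distortion caused by the adjacent alkoxy group, helped by its bulk next to the prenyl group; reversed addition could only give a 6,8-dioxygenated 7-prenyl isomer, and an 8-prenyl isomer cannot arise at all because 12 derives from the symmetric phenol 7. O-attack should win over C-attack because the enolate carbon is fully substituted while the formyl-derived oxygen is unhindered, and the crown-free caesium contact ion pair in THF should hold oxygen and ester on the same side of the double bond (Z), as closure demands. Dilute THF, slow aryne release by sparingly soluble CsF, and sieves that take up methanol keep protonation of 21 and deformylation of 18 behind the intramolecular acylation.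

Step 11
Reactants: 22 5,7,3',4'-tetrakis(methoxymethoxy)-6-(3-methylbut-2-enyl)isoflavone
Product: 23 8-iodo-5,7,3',4'-tetrakis(methoxymethoxy)-6-(3-methylbut-2-enyl)isoflavone
Conditions: NIS (1.05 equiv), CF3CO2H (10 mol %), MeCN, −20 → 0 °C, dark
Reagents that add atoms: N-iodosuccinimide, O=C1CCC(=O)N1I
Why: Electrophilic aromatic iodination goes to C8, the only free ring A position, which is activated by O1 and O7 (ortho) and O5 (para) as in other 5,7-dialkoxy(iso)flavones, while low temperature, one equivalent and exclusion of light hold back attack on the prenyl alkene and ring B.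

Step 12
Reactants: 24 methyl (2R)-oxirane-2-carboxylate (methyl (R)-glycidate)
Product: 26 2-[(2R)-oxiran-2-yl]propan-2-ol, via epoxy ketone 25 (not isolated)
Conditions: MeMgCl (2.2 equiv), THF, −78 → −30 °C; aq NH4Cl
Reagents that add atoms: methylmagnesium chloride, C[Mg]Cl
Why: Double Grignard addition to the ester is far faster at low temperature than uncatalysed epoxide opening, and the chiral-pool stereocentre takes no part, so the R configuration is kept.

Step 13
Reactants: 26 2-[(2R)-oxiran-2-yl]propan-2-ol
Product: 27 trimethyl({2-[(2R)-oxiran-2-yl]propan-2-yl}oxy)silane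
Conditions: TMSCl, imidazole, CH2Cl2, 0 °C → rt
Reagents that add atoms: chlorotrimethylsilane, C[Si](C)(C)Cl
Why: Imidazole-promoted silylation masks the tertiary hydroxyl, which would otherwise protonate the arylmagnesium reagent or start a Payne rearrangement.

Step 14
Reactants: 23 8-iodo-5,7,3',4'-tetrakis(methoxymethoxy)-6-(3-methylbut-2-enyl)isoflavone; 27 trimethyl({2-[(2R)-oxiran-2-yl]propan-2-yl}oxy)silane
Product: 30 8-[(2R)-2,3-dihydroxy-3-methylbutyl]-5,7,3',4'-tetrakis(methoxymethoxy)-6-(3-methylbut-2-enyl)isoflavone, via arylmagnesium chloride 28 (not isolated), via tertiary silyl ether 29 (not isolated)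
Conditions: i-PrMgCl·LiCl, THF, −40 °C; CuI (10 mol %), 27, −40 → 0 °C; aq NH4Cl; crude: TBAF, AcOH, THF, 0 °C
Reagents that add atoms: none
Why: Iodine–magnesium exchange with the turbo-Grignard reagent should be faster at low temperature than addition to the vinylogous ester of ring C, and the copper-catalysed SN2 epoxide opening occurs at the unsubstituted CH2, so the C–O bond at the stereocentre stays intact and C2'' is R before fluoride removes the TMS group.

Step 15
Reactants: 30 8-[(2R)-2,3-dihydroxy-3-methylbutyl]-5,7,3',4'-tetrakis(methoxymethoxy)-6-(3-methylbut-2-enyl)isoflavone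
Product: 31 8-[(2R)-3-hydroxy-3-methyl-2-(triethylsilyloxy)butyl]-5,7,3',4'-tetrakis(methoxymethoxy)-6-(3-methylbut-2-enyl)isoflavone
Conditions: TESCl, imidazole, CH2Cl2, 0 °C
Reagents that add atoms: chlorotriethylsilane, CC[Si](Cl)(CC)CC
Why: Sterically controlled selective silylation takes the secondary hydroxyl and leaves the tertiary one free for elimination.

Step 16
Reactants: 31 8-[(2R)-3-hydroxy-3-methyl-2-(triethylsilyloxy)butyl]-5,7,3',4'-tetrakis(methoxymethoxy)-6-(3-methylbut-2-enyl)isoflavone
Product: 33 8-[(2R)-3-methyl-2-(triethylsilyloxy)but-3-enyl]-5,7,3',4'-tetrakis(methoxymethoxy)-6-(3-methylbut-2-enyl)isoflavone, via chlorosulfite 32 (not isolated)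
Conditions: SOCl2, pyridine, CH2Cl2, −20 → 0 °C
Reagents that add atoms: none
Why: Thionyl chloride–pyridine dehydration (E2 from the chlorosulfite) removes one of six exposed methyl hydrogens rather than the single hindered C2''–H beside OTES, which gives the isopropenyl group and leaves the stereocentre untouched.

Step 17
Reactants: 33 8-[(2R)-3-methyl-2-(triethylsilyloxy)but-3-enyl]-5,7,3',4'-tetrakis(methoxymethoxy)-6-(3-methylbut-2-enyl)isoflavone
Product: 34 3-(3,4-dihydroxyphenyl)-5,7-dihydroxy-8-[(2R)-2-hydroxy-3-methylbut-3-enyl]-6-(3-methylbut-2-enyl)-4H-chromen-4-one (target)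
Conditions: HCl (cat., 0.5 M), MeOH, 40 °C
Reagents that add atoms: none
Why: Acid-catalysed methanolysis (acetal exchange and silyl ether solvolysis) removes the four aryl MOM ethers and the TES ether in one operation, and the mild temperature should prevent chroman formation from the prenyl group and ionisation of the allylic alcohol, so R is retained.

Compound list
1 | phloroglucinol | Oc1cc(O)cc(O)c1 | starting material
2 | 3,5-bis(methoxymethoxy)phenol | COCOc1cc(O)cc(OCOC)c1 | intermediate
3 | [3,5-bis(methoxymethoxy)phenoxy]triisopropylsilane | COCOc1cc(OCOC)cc(O[Si](C(C)C)(C(C)C)C(C)C)c1 | intermediate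
4 | prenyl bromide | CC(C)=CCBr | starting material
5 | 2,6-bis(methoxymethoxy)-4-(triisopropylsilyloxy)phenyllithium | [Li]c1c(OCOC)cc(O[Si](C(C)C)(C(C)C)C(C)C)cc1OCOC | intermediate
6 | [3,5-bis(methoxymethoxy)-4-(3-methylbut-2-enyl)phenoxy]triisopropylsilane | CC(C)=CCc1c(OCOC)cc(O[Si](C(C)C)(C(C)C)C(C)C)cc1OCOC | intermediate
7 | 3,5-bis(methoxymethoxy)-4-(3-methylbut-2-enyl)phenol | CC(C)=CCc1c(OCOC)cc(O)cc1OCOC | intermediate
8 | 2-bromo-3,5-bis(methoxymethoxy)-4-(3-methylbut-2-enyl)phenol | CC(C)=CCc1c(OCOC)cc(O)c(Br)c1OCOC | intermediate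
9 | [2-bromo-3,5-bis(methoxymethoxy)-4-(3-methylbut-2-enyl)phenoxy]trimethylsilane | CC(C)=CCc1c(OCOC)cc(O[Si](C)(C)C)c(Br)c1OCOC | intermediate
10 | 2,4-bis(methoxymethoxy)-3-(3-methylbut-2-enyl)-6-(trimethylsilyloxy)phenyllithium | CC(C)=CCc1c(OCOC)cc(O[Si](C)(C)C)c([Li])c1OCOC | intermediate
11 | lithium 3,5-bis(methoxymethoxy)-4-(3-methylbut-2-enyl)-2-(trimethylsilyl)phenoxide | CC(C)=CCc1c(OCOC)cc(O[Li])c([Si](C)(C)C)c1OCOC | intermediate
12 | 3,5-bis(methoxymethoxy)-4-(3-methylbut-2-enyl)-2-(trimethylsilyl)phenyl trifluoromethanesulfonate | CC(C)=CCc1c(OCOC)cc(OS(=O)(=O)C(F)(F)F)c([Si](C)(C)C)c1OCOC | intermediate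
13 | 3,4-dihydroxyphenylacetic acid | OC(=O)Cc1ccc(O)c(O)c1 | starting material
14 | methyl 3,4-dihydroxyphenylacetate | COC(=O)Cc1ccc(O)c(O)c1 | intermediate
15 | methyl 3,4-bis(methoxymethoxy)phenylacetate | COC(=O)Cc1ccc(OCOC)c(OCOC)c1 | intermediate
16 | methyl formate | COC=O | starting material
17 | sodium enolate of 18 | COC(=O)C(=C[O-])c1ccc(OCOC)c(OCOC)c1.[Na+] | intermediate
18 | methyl 2-[3,4-bis(methoxymethoxy)phenyl]-3-hydroxyprop-2-enoate (mobile enol, hydrogen-bonded Z form expected to dominate) | COC(=O)C(=CO)c1ccc(OCOC)c(OCOC)c1 | intermediate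
19 | caesium enolate of 18 | COC(=O)C(=C[O-])c1ccc(OCOC)c(OCOC)c1.[Cs+] | intermediate
20 | 3,5-bis(methoxymethoxy)-4-(3-methylbut-2-enyl)benzyne | COCOC1=CC#CC(OCOC)=C1CC=C(C)C | intermediate
21 | methyl (Z)-3-[2-caesio-3,5-bis(methoxymethoxy)-4-(3-methylbut-2-enyl)phenoxy]-2-[3,4-bis(methoxymethoxy)phenyl]prop-2-enoate | COC(=O)/C(=C\Oc1cc(OCOC)c(CC=C(C)C)c(OCOC)c1[Cs])c1ccc(OCOC)c(OCOC)c1 | intermediate
22 | 5,7,3',4'-tetrakis(methoxymethoxy)-6-(3-methylbut-2-enyl)isoflavone | COCOc1cc2occ(-c3ccc(OCOC)c(OCOC)c3)c(=O)c2c(OCOC)c1CC=C(C)C | intermediate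
23 | 8-iodo-5,7,3',4'-tetrakis(methoxymethoxy)-6-(3-methylbut-2-enyl)isoflavone | COCOc1c(I)c2occ(-c3ccc(OCOC)c(OCOC)c3)c(=O)c2c(OCOC)c1CC=C(C)C | intermediate
24 | methyl (2R)-oxirane-2-carboxylate | COC(=O)[C@H]1CO1 | starting material
25 | 1-[(2R)-oxiran-2-yl]ethan-1-one | CC(=O)[C@H]1CO1 | intermediate
26 | 2-[(2R)-oxiran-2-yl]propan-2-ol | CC(C)(O)[C@H]1CO1 | intermediate
27 | trimethyl({2-[(2R)-oxiran-2-yl]propan-2-yl}oxy)silane | CC(C)(O[Si](C)(C)C)[C@H]1CO1 | intermediate
28 | 8-(chloromagnesio)-5,7,3',4'-tetrakis(methoxymethoxy)-6-(3-methylbut-2-enyl)isoflavone | COCOc1c([Mg]Cl)c2occ(-c3ccc(OCOC)c(OCOC)c3)c(=O)c2c(OCOC)c1CC=C(C)C | intermediate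
29 | 8-[(2R)-2-hydroxy-3-methyl-3-(trimethylsilyloxy)butyl]-5,7,3',4'-tetrakis(methoxymethoxy)-6-(3-methylbut-2-enyl)isoflavone | CC(C)(O[Si](C)(C)C)[C@H](O)Cc1c(OCOC)c(CC=C(C)C)c(OCOC)c2c(=O)c(-c3ccc(OCOC)c(OCOC)c3)coc12 | intermediate
30 | 8-[(2R)-2,3-dihydroxy-3-methylbutyl]-5,7,3',4'-tetrakis(methoxymethoxy)-6-(3-methylbut-2-enyl)isoflavone | CC(C)(O)[C@H](O)Cc1c(OCOC)c(CC=C(C)C)c(OCOC)c2c(=O)c(-c3ccc(OCOC)c(OCOC)c3)coc12 | intermediate
31 | 8-[(2R)-3-hydroxy-3-methyl-2-(triethylsilyloxy)butyl]-5,7,3',4'-tetrakis(methoxymethoxy)-6-(3-methylbut-2-enyl)isoflavone | CC(C)(O)[C@H](O[Si](CC)(CC)CC)Cc1c(OCOC)c(CC=C(C)C)c(OCOC)c2c(=O)c(-c3ccc(OCOC)c(OCOC)c3)coc12 | intermediate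
32 | tertiary chlorosulfite of 31 | CC(C)(OS(=O)Cl)[C@H](O[Si](CC)(CC)CC)Cc1c(OCOC)c(CC=C(C)C)c(OCOC)c2c(=O)c(-c3ccc(OCOC)c(OCOC)c3)coc12 | intermediate
33 | 8-[(2R)-3-methyl-2-(triethylsilyloxy)but-3-enyl]-5,7,3',4'-tetrakis(methoxymethoxy)-6-(3-methylbut-2-enyl)isoflavone | C=C(C)[C@H](O[Si](CC)(CC)CC)Cc1c(OCOC)c(CC=C(C)C)c(OCOC)c2c(=O)c(-c3ccc(OCOC)c(OCOC)c3)coc12 | intermediate
34 | 3-(3,4-dihydroxyphenyl)-5,7-dihydroxy-8-[(2R)-2-hydroxy-3-methylbut-3-enyl]-6-(3-methylbut-2-enyl)-4H-chromen-4-one | C=C(C)[C@H](O)Cc1c(O)c(CC=C(C)C)c(O)c2c(=O)c(-c3ccc(O)c(O)c3)coc12 | target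

Total step count: 17.
Longest linear sequence: 12 (steps 1–6, 10, 11, 14–17).

Steps most likely to fail

Step 10. Four processes threaten this step.
- The ambident enolate may react through carbon and enter the acyl-alkylation manifold.
- The aryl anion may be protonated before it reaches the ester.
- O-arylation may occur from the E geometry, so that ring closure is impossible.
- Liberated methoxide may deformylate the enol partner.

The fallback is the known deoxybenzoin route. It sets out from 8 and 15 and comes back at 22. Ester 15 is converted with MeNHOMe·HCl and i-PrMgCl (THF, −20 °C) into the Weinreb amide 2-[3,4-bis(methoxymethoxy)phenyl]-N-methoxy-N-methylacetamide F1. Bromophenol 8 is treated with n-BuLi (2.2 equiv, THF, −78 °C) for deprotonation and bromine–lithium exchange. It is then acylated with F1 to give the deoxybenzoin 1-[6-hydroxy-2,4-bis(methoxymethoxy)-3-(3-methylbut-2-enyl)phenyl]-2-[3,4-bis(methoxymethoxy)phenyl]ethanone F2. Heating F2 with N,N-dimethylformamide dimethyl acetal (toluene, 90 °C) supplies C2 and closes ring C to 22. The symmetry of 7 again fixes the prenyl group at C6.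

Step 14. Three processes threaten this step.
- The exchange reagent or the arylmagnesium species may add to C2 or C4 of ring C.
- The doubly ortho-substituted arylmagnesium may be protonated while opening of the neopentyl-type epoxide lags.
- Chloride may open the epoxide instead.

The fallback sets out from 23 and comes back at 29. The C8–C1'' bond is made by palladium catalysis, and the stereocentre is set by reagent control instead of the chiral pool. Commercial 3-hydroxy-3-methylbutan-2-one is silylated (TMSCl, imidazole) to 3-methyl-3-(trimethylsilyloxy)butan-2-one F3, which can enolise only at its methyl group. Ketone α-arylation of F3 with 23 (Pd2(dba)3, XPhos, K3PO4, toluene, 80 °C) gives 8-[3-methyl-2-oxo-3-(trimethylsilyloxy)butyl]-5,7,3',4'-tetrakis(methoxymethoxy)-6-(3-methylbut-2-enyl)isoflavone F4. Corey–Bakshi–Shibata reduction of F4 with the (S)-methyl oxazaborolidine and catecholborane (toluene, −78 °C) follows. With the C(OTMS)Me2 group as the large substituent, it should deliver the R alcohol 29. This is desilylated as in step 14.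

Step 11. Three processes threaten this step.
- The iodonium source may attack the prenyl double bond with participation of a neighbouring MOM oxygen.
- Ring B may be iodinated in competition.
- Trace acid may strip the 5-O-MOM group.

The fallback sets out from 22 and comes back at 23. It replaces electrophilic substitution by deprotonative metalation. LDA added to 22 and TMSCl (THF, −78 °C, in situ quench) silylates the most acidic position, C2–H. This gives 5,7,3',4'-tetrakis(methoxymethoxy)-6-(3-methylbut-2-enyl)-2-(trimethylsilyl)isoflavone F5. Lithium 2,2,6,6-tetramethylpiperidide (THF, −78 °C) then removes C8–H, which lies between O1 and the 7-OMOM group. Quenching with I2 gives 8-iodo-5,7,3',4'-tetrakis(methoxymethoxy)-6-(3-methylbut-2-enyl)-2-(trimethylsilyl)isoflavone F6. TBAF and AcOH (THF, 0 °C) remove the C2 silyl group to give 23.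

Further compounds
F1 | step 10 | 2-[3,4-bis(methoxymethoxy)phenyl]-N-methoxy-N-methylacetamide | CON(C)C(=O)Cc1ccc(OCOC)c(OCOC)c1
F2 | step 10 | 1-[6-hydroxy-2,4-bis(methoxymethoxy)-3-(3-methylbut-2-enyl)phenyl]-2-[3,4-bis(methoxymethoxy)phenyl]ethanone | O=C(Cc1ccc(OCOC)c(OCOC)c1)c1c(O)cc(OCOC)c(CC=C(C)C)c1OCOC
F3 | step 14 | 3-methyl-3-(trimethylsilyloxy)butan-2-one | CC(=O)C(C)(C)O[Si](C)(C)C
F4 | step 14 | 8-[3-methyl-2-oxo-3-(trimethylsilyloxy)butyl]-5,7,3',4'-tetrakis(methoxymethoxy)-6-(3-methylbut-2-enyl)isoflavone | CC(C)(O[Si](C)(C)C)C(=O)Cc1c(OCOC)c(CC=C(C)C)c(OCOC)c2c(=O)c(-c3ccc(OCOC)c(OCOC)c3)coc12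
F5 | step 11 | 5,7,3',4'-tetrakis(methoxymethoxy)-6-(3-methylbut-2-enyl)-2-(trimethylsilyl)isoflavone | COCOc1cc2oc([Si](C)(C)C)c(-c3ccc(OCOC)c(OCOC)c3)c(=O)c2c(OCOC)c1CC=C(C)C
F6 | step 11 | 8-iodo-5,7,3',4'-tetrakis(methoxymethoxy)-6-(3-methylbut-2-enyl)-2-(trimethylsilyl)isoflavone | COCOc1c(I)c2oc([Si](C)(C)C)c(-c3ccc(OCOC)c(OCOC)c3)c(=O)c2c(OCOC)c1CC=C(C)C
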